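Remark on the chemistry: 13 has no stereocentre. The central carbon of diketone 10 is a stereocentre, but 10 is used as the racemate (largely enolised) and that centre vanishes in step 5, so no stereocontrol is planned. The atom mapping of 10 onto 11 and 13 was checked (ketone-bearing aryl carbon becomes C4a, the brominated carbons C8a and C5, the methoxy carbons C8 and C6, the benzyloxy carbon C7) and needs no correction.

## Structural features

The target 13 is a flavone: a pyran-4-one (ring C) fused to a benzene ring (ring A) through the C4a–C8a bond, with a 4-methoxyphenyl ring (ring B) attached at C2 by a single aryl–aryl-type C–C bond. Ring C carries a methoxy group at C3 and the carbonyl at C4. Ring A is fully substituted, with methoxy groups at C5, C6 and C8 and the only free hydroxyl at C7. There is no stereocentre, so no stereocentres stand next to each other and every difficulty is one of regiochemistry. The fragile points are the C5 methyl ether (peri to the C4 carbonyl, the first to be lost under Lewis acids), the pyranone ring (opened at C2 by hot nucleophilic base) and the C7 oxygen, which must stay distinguishable from four methyl ethers to the end. The real problem is the hexasubstituted ring A with four contiguous oxygens of which exactly one is unmethylated. The key step exploits the fact that, with the C7 oxygen masked, C6 and C8 carry identical groups, so a line through C4a and C7 is a mirror element of ring A whenever C5 and C8a bear the same substituent. A 2,6-dibromoaryl ketone can therefore form the O1–C8a bond at either bromine and keeps the other bromine exactly at C5, where the last methoxy group is needed.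

## Logic of the disconnections

13 to 12: the O–CH2 bond of a benzyl ether on the C7 oxygen is cut. This keeps the one free phenol distinct from the methyl ethers throughout. The forward step must remove the benzyl group without reducing C2=C3 and without acid that would endanger the C5 methyl ether, which points to neutral hydrogenolysis.

12 to 11: the C5–O bond of the C5 methoxy group is cut, leaving bromine at C5. The gain is that ring A of 11 descends from a symmetric dibromide. The forward step needs a copper-assisted bromide-to-methoxide exchange at a crowded position, helped by the peri carbonyl, without opening ring C.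

11 to 10: the O1–C8a bond is cut, opening ring C to an acyclic 1,3-diketone whose aryl ketone has two equivalent ortho bromines. One ring is removed and the ring A half becomes mirror-symmetric. The forward step must arylate the enolate on oxygen, once only.

10 to 8 and 9: the bond between the methoxy-bearing central carbon (future C3) and the carbonyl carbon on ring A (future C4) is cut. This divides the molecule into two halves of similar size, an aroyl chloride 8 (from acid 4) and an enolate 9 (from ketone 7). The forward step must acylate the enolate on carbon with a di-ortho-substituted acyl chloride.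

7 to 5 and 6: the aryl–carbonyl bond para to the methoxy group is cut. Both pieces are commercial. The forward acylation must be para-selective and must spare the aliphatic methyl ether.

4 to 3: both C–Br bonds are cut. The forward step needs a double electrophilic substitution at the only two free ring positions, with no attack at the carboxyl-bearing carbon and no loss of the benzyl ether.

3 to 1 (through 2): the benzyl–oxygen bond on the phenol is cut. The carboxylate is alkylated as well, so the route passes through 2 and the ester is hydrolysed at once. This is done before bromination because an ester flanked by two bromines would resist saponification.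

## Other disconnections considered

Alternative 1: The cut removes C4 itself: C4a–C4 and C4–C3 are broken and C4 comes from carbon monoxide (A2).
- **Forward key step:** 1-(benzyloxy)-4-iodo-2,3,5,6-tetramethoxybenzene (A1), A2 and the enolate of 7 would be joined with Pd(dba)2 and Xantphos. Zerovalent palladium inserts into the C–I bond, A2 inserts to give an aroylpalladium species, and the enolate is acylated on carbon. This should give the open-chain diketone A3, 1-[4-(benzyloxy)-2,3,5,6-tetramethoxyphenyl]-2-methoxy-3-(4-methoxyphenyl)propane-1,3-dione.
- **In favour:** three components meet in one step, ketone 7 is reused, and A1 has the same mirror symmetry as ring A of 10. The C5 methoxy group is present from the start, so no late halide exchange is needed, and the O- versus C-acylation question of step 4 does not arise. On these two points this alternative is the better.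
- **Against:** no ring closes in the key step. Ring C could then be closed only by removing one of the two equivalent ortho methyl groups in the presence of three other methyl ethers and a benzyl ether, followed by cyclodehydration. Lewis acids that cleave ortho-acyl methyl ethers also attack benzyl ethers. A1 is a hexasubstituted, pentaoxygenated iodoarene needing several steps of its own, and A2 is a toxic gas.
- **Comparison:** on structure the two plans use the same symmetry. On mechanism the palladium acylation is at least the equal of step 4, but the ring closure is weaker than displacing a bromide. On step economy the count would be about nine or ten against seven.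

Alternative 2: Ring A is not taken from an arene. The C8–C8a bond is cut (and, one step back, C4a–C5), so that C5 to C8 come from a squaric ester.
- **Forward key step:** a pyranone metalated at the future C4a, made from 5-bromo-3-methoxy-2-(4-methoxyphenyl)-4H-pyran-4-one (A5), would add to 3-tert-butoxy-4-methoxycyclobut-3-ene-1,2-dione (A4). The adduct is the racemic carbinol A6, 2-tert-butoxy-4-hydroxy-3-methoxy-4-[5-methoxy-6-(4-methoxyphenyl)-4-oxo-4H-pyran-3-yl]cyclobut-2-en-1-one. Heating A6 in xylene should open the four-membered ring to a dienylketene, whose ketene carbon bonds to the pyranone carbon next to oxygen in a 6π electrocyclisation. Tautomerisation would give the hydroquinone A7, 7-tert-butoxy-5,8-dihydroxy-3,6-dimethoxy-2-(4-methoxyphenyl)-4H-chromen-4-one. Double O-methylation and acidic loss of the tert-butyl group would lead to 13.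
- **In favour:** the whole hexasubstituted ring A with its four oxygens forms in one thermal, reagent-free step. The C7 oxygen is differentiated from the outset, and no copper or halide exchange is needed. In this respect it is the equal of the chosen plan or better.
- **Against:** the two carbonyls of A4 differ only in the alkoxy groups on the neighbouring carbons, so the site of addition is weakly controlled. A metalated pyranone is prone to ring opening. The tert-butyl ether may be lost at the temperature of the rearrangement. A7 is an electron-rich hydroquinone that oxidises easily, and its chelated C5 hydroxyl is methylated slowly.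
- **Comparison:** on structure the alternative is more direct for ring A. On mechanism it depends on two selectivities that the chosen plan avoids through symmetry. On step economy A5 and A4 each need separate preparation, so the route would be about ten steps.

Alternative 3: The C4a–C5 bond is cut and ring A is folded from a polyketide-like chain on a pyranone derived from kojic acid (A8).
- **Forward key step:** the keto ester A9, methyl 2,4-dimethoxy-4-[5-methoxy-6-(4-methoxyphenyl)-4-oxo-4H-pyran-2-yl]-3-oxobutanoate, would be treated with NaOMe. The extended enolate through the pyranone makes the ring carbon C4a nucleophilic, it attacks the ester carbon (C5) in a Claisen cyclisation, and enolisation gives the diphenol A10, 5,7-dihydroxy-3,6,8-trimethoxy-2-(4-methoxyphenyl)-4H-chromen-4-one.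
- **In favour:** no transition metal and no halogen are needed, and cheap A8 supplies ring C with the C3 oxygen and C4 carbonyl in place. The closure is an intramolecular six-membered one driven by aromatisation. In reliability of the ring-forming event it is the equal of the chosen plan, and in avoiding metals it is the better.
- **Against:** A10 has free hydroxyls at both C5 and C7, but 13 needs C5 methylated and C7 free. That is the reverse of the intrinsic order, since the unchelated, more acidic C7 hydroxyl reacts first, so a protect, methylate, deprotect sequence must follow. The most acidic proton of A9 lies between ketone and ester, so the productive enolate is a dianion. Building A9 needs arylation of the pyranone, O-methylation and a doubly methoxylated four-carbon chain.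
- **Comparison:** on structure the chosen plan solves the C5/C7 differentiation that this one creates. On mechanism both closures are sound. On step economy this alternative is clearly longer.

Key step: step 5

## Route

Step 1
Reactants: 1 syringic acid (4-hydroxy-3,5-dimethoxybenzoic acid)
Product: 3 4-(benzyloxy)-3,5-dimethoxybenzoic acid, via benzyl 4-(benzyloxy)-3,5-dimethoxybenzoate 2 (not isolated)
Conditions: BnBr (2.3 equiv), K2CO3, DMF, 60 °C; then NaOH, MeOH/H2O, 70 °C; then aq. HCl
Reagents that add atoms: benzyl bromide, BrCc1ccccc1
Why: Williamson alkylation benzylates the phenoxide and, unavoidably, the carboxylate; the unhindered benzyl ester 2 is saponified in the same pot while the aryl benzyl ether is inert to hydroxide. Hydrolysis is placed here because an ester flanked by two bromines would later resist saponification.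

Step 2
Reactants: 3 4-(benzyloxy)-3,5-dimethoxybenzoic acid
Product: 4 4-(benzyloxy)-2,6-dibromo-3,5-dimethoxybenzoic acid
Conditions: Br2 (2.3 equiv), NaOAc, AcOH, 25 to 45 °C, dark
Reagents that add atoms: bromine, BrBr
Why: Electrophilic aromatic bromination: C2 and C6 are the only free ring positions and each is ortho to one methoxy group and para to the other, whereas the carboxyl-bearing carbon is activated only by the para benzyloxy group and the benzyl phenyl ring is unactivated. NaOAc traps HBr so that the benzyl ether is not cleaved.

Step 3
Reactants: 5 anisole; 6 methoxyacetyl chloride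
Product: 7 2-methoxy-1-(4-methoxyphenyl)ethanone
Conditions: AlCl3 (1.2 equiv), CH2Cl2, 0 °C to rt; cold dilute HCl
Reagents that add atoms: none
Why: Friedel–Crafts acylation; the methoxy group directs the AlCl3-complexed acylium ion to the para position and the deactivated product is not acylated again. Low temperature and short contact keep AlCl3 from cleaving either methyl ether.

Step 4
Reactants: 4 4-(benzyloxy)-2,6-dibromo-3,5-dimethoxybenzoic acid; 7 2-methoxy-1-(4-methoxyphenyl)ethanone
Product: 10 racemic 1-[4-(benzyloxy)-2,6-dibromo-3,5-dimethoxyphenyl]-2-methoxy-3-(4-methoxyphenyl)propane-1,3-dione, via 4-(benzyloxy)-2,6-dibromo-3,5-dimethoxybenzoyl chloride 8 (not isolated), via lithium (Z)-2-methoxy-1-(4-methoxyphenyl)ethenolate 9 (not isolated)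
Conditions: (a) 4, (COCl)2, DMF (cat.), CH2Cl2, 0 °C to rt, evaporate; (b) 7 (2.1 equiv), LiN(SiMe3)2 (2.1 equiv), THF/toluene, −78 °C; then 8, −78 to 0 °C; dilute HCl
Reagents that add atoms: none
Why: Crossed Claisen-type C-acylation of a preformed lithium enolate by an acid chloride made in situ with oxalyl chloride. The chelated lithium enolate in a weakly polar medium should react through carbon, and the second equivalent of 9 deprotonates the more acidic diketone as it forms, which blocks O-acylation or a second acylation of 10 and returns as 7. Enolates do not exchange with aryl bromides, so both C–Br bonds survive.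

Step 5
Reactants: 10 racemic 1-[4-(benzyloxy)-2,6-dibromo-3,5-dimethoxyphenyl]-2-methoxy-3-(4-methoxyphenyl)propane-1,3-dione
Product: 11 7-(benzyloxy)-5-bromo-3,6,8-trimethoxy-2-(4-methoxyphenyl)-4H-chromen-4-one
Conditions: CuI (10 mol %), 1,10-phenanthroline (20 mol %), Cs2CO3 (2 equiv), dry DMF, 80 °C, N2
Reagents that add atoms: none
Why: Cs2CO3 converts 10 into its 1,3-diketonate, which binds monovalent copper; the metal inserts into one ortho C–Br bond and the resulting trivalent copper aryl enolate collapses by C–O reductive elimination, forming O1–C8a and returning monovalent copper. The closest known reaction type is the copper-catalysed intramolecular O-arylation (Ullmann condensation) of 1-(2-haloaryl)-1,3-diketones to flavones. Ring C closes as a six-membered ring by attack of the enolate oxygen of the 4-methoxybenzoyl carbonyl on the arene carbon, with bromide leaving outside the new ring (6-exo mode through a seven-membered cupracycle). No stereocentre is created, and the racemic centre of 10 disappears as its carbon becomes C3 of the C2=C3 double bond. O- over C-arylation needs no reagent control, because the central carbon or the proximal oxygen could only close four-membered rings. The choice between the two bromines is removed by the mirror element through C4a and C7 of ring A, so either closure gives the same product with the remaining bromine at C5. A second cyclisation cannot follow because the only enolate oxygen is consumed, and moderate temperature with exclusion of water should limit loss of the C5 bromine and retro-Claisen cleavage.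

Step 6
Reactants: 11 7-(benzyloxy)-5-bromo-3,6,8-trimethoxy-2-(4-methoxyphenyl)-4H-chromen-4-one
Product: 12 7-(benzyloxy)-3,5,6,8-tetramethoxy-2-(4-methoxyphenyl)-4H-chromen-4-one
Conditions: NaOMe (5 equiv, in MeOH), CuBr (20 mol %), DMF, 100 °C, N2
Reagents that add atoms: sodium methoxide, C[O-].[Na+]
Why: Copper-catalysed Ullmann-type methoxylation of an aryl bromide; the C5–Br bond is peri to the C4 carbonyl, which coordinates copper and stabilises the developing negative charge, so substitution is assisted at this otherwise electron-rich position. The benzyl and methyl ethers are inert to methoxide.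

Step 7
Reactants: 12 7-(benzyloxy)-3,5,6,8-tetramethoxy-2-(4-methoxyphenyl)-4H-chromen-4-one
Product: 13 7-hydroxy-3,5,6,8-tetramethoxy-2-(4-methoxyphenyl)-4H-chromen-4-one (CNP0495887.0)
Conditions: H2 (1 atm), 10% Pd/C, EtOAc/MeOH, rt
Reagents that add atoms: none
Why: Catalytic hydrogenolysis of the aryl benzyl ether under neutral conditions; the tetrasubstituted, conjugated C2=C3 bond of a flavone should not be reduced at room temperature and 1 atm, and no Lewis acid is present that could remove the C5 methyl group.

## Compound list

1 | syringic acid (4-hydroxy-3,5-dimethoxybenzoic acid) | COc1cc(C(=O)O)cc(OC)c1O | starting material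
2 | benzyl 4-(benzyloxy)-3,5-dimethoxybenzoate | COc1cc(C(=O)OCc2ccccc2)cc(OC)c1OCc1ccccc1 | intermediate
3 | 4-(benzyloxy)-3,5-dimethoxybenzoic acid | COc1cc(C(=O)O)cc(OC)c1OCc1ccccc1 | intermediate
4 | 4-(benzyloxy)-2,6-dibromo-3,5-dimethoxybenzoic acid | COc1c(Br)c(C(=O)O)c(Br)c(OC)c1OCc1ccccc1 | intermediate
5 | anisole | COc1ccccc1 | starting material
6 | methoxyacetyl chloride | COCC(=O)Cl | starting material
7 | 2-methoxy-1-(4-methoxyphenyl)ethanone | COCC(=O)c1ccc(OC)cc1 | intermediate
8 | 4-(benzyloxy)-2,6-dibromo-3,5-dimethoxybenzoyl chloride | COc1c(Br)c(C(=O)Cl)c(Br)c(OC)c1OCc1ccccc1 | intermediate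
9 | lithium (Z)-2-methoxy-1-(4-methoxyphenyl)ethenolate (chelated enolate of 7) | [Li+].CO/C=C(\[O-])c1ccc(OC)cc1 | intermediate
10 | 1-[4-(benzyloxy)-2,6-dibromo-3,5-dimethoxyphenyl]-2-methoxy-3-(4-methoxyphenyl)propane-1,3-dione (racemic, enolisable) | COc1ccc(C(=O)C(OC)C(=O)c2c(Br)c(OC)c(OCc3ccccc3)c(OC)c2Br)cc1 | intermediate
11 | 7-(benzyloxy)-5-bromo-3,6,8-trimethoxy-2-(4-methoxyphenyl)-4H-chromen-4-one | COc1ccc(-c2oc3c(OC)c(OCc4ccccc4)c(OC)c(Br)c3c(=O)c2OC)cc1 | intermediate
12 | 7-(benzyloxy)-3,5,6,8-tetramethoxy-2-(4-methoxyphenyl)-4H-chromen-4-one | COc1ccc(-c2oc3c(OC)c(OCc4ccccc4)c(OC)c(OC)c3c(=O)c2OC)cc1 | intermediate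
13 | 7-hydroxy-3,5,6,8-tetramethoxy-2-(4-methoxyphenyl)-4H-chromen-4-one | COc1ccc(-c2oc3c(OC)c(O)c(OC)c(OC)c3c(=O)c2OC)cc1 | target

## Step count and least certain steps

Total step count: 7. Longest linear sequence: 6 steps (steps 1, 2, 4, 5, 6, 7 from syringic acid); step 3 is a one-step branch.

Step 5 (key step). The most likely failure is slow insertion of copper into the crowded, electron-rich C–Br bond, which is flanked by a methoxy group and the acyl carbon. That would leave time for reductive loss of bromine or base-induced retro-Claisen cleavage of the diketone. The fallback changes the substrate and not the disconnection. Starting from 3, double iodination (N-iodosuccinimide, CF3CO2H, MeCN) would give 4-(benzyloxy)-2,6-diiodo-3,5-dimethoxybenzoic acid F1. Oxalyl chloride would convert it into 4-(benzyloxy)-2,6-diiodo-3,5-dimethoxybenzoyl chloride F2, which would acylate 9 as in step 4 to give 1-[4-(benzyloxy)-2,6-diiodo-3,5-dimethoxyphenyl]-2-methoxy-3-(4-methoxyphenyl)propane-1,3-dione F3. The weaker C–I bond should let CuI/Cs2CO3 close ring C near 40–50 °C to 7-(benzyloxy)-5-iodo-3,6,8-trimethoxy-2-(4-methoxyphenyl)-4H-chromen-4-one F4. Methoxylation of F4 (NaOMe, CuI, DMF/MeOH, 80 °C) rejoins the route at 12.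

Step 4. The risk is acylation of the enolate on oxygen, or sluggish attack at a carbonyl shielded by two ortho bromines, so that enol ester formation or over-acylation competes. The fallback forms the same C–C bond at the aldehyde oxidation level, where only carbon attack is possible. Starting from 8, reduction with LiAlH(OtBu)3 (THF, −78 °C) would give 4-(benzyloxy)-2,6-dibromo-3,5-dimethoxybenzaldehyde F5. Aldol addition of 9 (THF, −78 °C) would give 3-[4-(benzyloxy)-2,6-dibromo-3,5-dimethoxyphenyl]-3-hydroxy-2-methoxy-1-(4-methoxyphenyl)propan-1-one F6 as a mixture of diastereomers. Oxidation with Dess–Martin periodinane (NaHCO3, CH2Cl2) would converge on 10, where the route is rejoined.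

Step 2. The risks are ipso attack at the carboxyl-bearing carbon with loss of CO2, stalling after the first bromination as the ring is deactivated and the methoxy groups are twisted out of conjugation, and acidolysis of the benzyl ether if HBr is not fully buffered. The fallback starts from 2, isolated instead of being saponified. The ester cannot decarboxylate; bromination with N-bromosuccinimide in MeCN would give benzyl 4-(benzyloxy)-2,6-dibromo-3,5-dimethoxybenzoate F7. The hindered ester would then be cleaved with anhydrous hydroxide (KOtBu/H2O, THF/DMSO, rt), which is known to hydrolyse di-ortho-substituted benzoates, returning to the route at 4.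

Step 6. The risks are reductive removal of bromine instead of C–O bond formation, and opening of ring C by addition of methoxide at C2 at the temperature needed. The fallback starts from 11 and separates C–O bond formation from methylation. A palladium-catalysed hydroxylation with benzaldoxime as hydroxide surrogate (Pd2(dba)3, tBuBrettPhos, Cs2CO3, DMF, 80 °C) proceeds through zerovalent palladium insertion and base-induced loss of benzonitrile from the O-aryl oxime. It would give 7-(benzyloxy)-5-hydroxy-3,6,8-trimethoxy-2-(4-methoxyphenyl)-4H-chromen-4-one F8. Methylation of the chelated C5 hydroxyl (MeI, K2CO3, DMF, 40 °C) rejoins the route at 12.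

## Further compounds

F1 | step 5 | 4-(benzyloxy)-2,6-diiodo-3,5-dimethoxybenzoic acid | COc1c(I)c(C(=O)O)c(I)c(OC)c1OCc1ccccc1
F2 | step 5 | 4-(benzyloxy)-2,6-diiodo-3,5-dimethoxybenzoyl chloride | COc1c(I)c(C(=O)Cl)c(I)c(OC)c1OCc1ccccc1
F3 | step 5 | 1-[4-(benzyloxy)-2,6-diiodo-3,5-dimethoxyphenyl]-2-methoxy-3-(4-methoxyphenyl)propane-1,3-dione (racemic, enolisable) | COc1ccc(C(=O)C(OC)C(=O)c2c(I)c(OC)c(OCc3ccccc3)c(OC)c2I)cc1
F4 | step 5 | 7-(benzyloxy)-5-iodo-3,6,8-trimethoxy-2-(4-methoxyphenyl)-4H-chromen-4-one | COc1ccc(-c2oc3c(OC)c(OCc4ccccc4)c(OC)c(I)c3c(=O)c2OC)cc1
F5 | step 4 | 4-(benzyloxy)-2,6-dibromo-3,5-dimethoxybenzaldehyde | COc1c(Br)c(C=O)c(Br)c(OC)c1OCc1ccccc1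
F6 | step 4 | 3-[4-(benzyloxy)-2,6-dibromo-3,5-dimethoxyphenyl]-3-hydroxy-2-methoxy-1-(4-methoxyphenyl)propan-1-one (racemic mixture of syn and anti diastereomers) | COc1ccc(C(=O)C(OC)C(O)c2c(Br)c(OC)c(OCc3ccccc3)c(OC)c2Br)cc1
F7 | step 2 | benzyl 4-(benzyloxy)-2,6-dibromo-3,5-dimethoxybenzoate | COc1c(Br)c(C(=O)OCc2ccccc2)c(Br)c(OC)c1OCc1ccccc1
F8 | step 6 | 7-(benzyloxy)-5-hydroxy-3,6,8-trimethoxy-2-(4-methoxyphenyl)-4H-chromen-4-one | COc1ccc(-c2oc3c(OC)c(OCc4ccccc4)c(OC)c(O)c3c(=O)c2OC)cc1
A1 | alternative 1 | 1-(benzyloxy)-4-iodo-2,3,5,6-tetramethoxybenzene | COc1c(OC)c(OCc2ccccc2)c(OC)c(OC)c1I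
A2 | alternative 1 | carbon monoxide | [C-]#[O+]
A3 | alternative 1 | 1-[4-(benzyloxy)-2,3,5,6-tetramethoxyphenyl]-2-methoxy-3-(4-methoxyphenyl)propane-1,3-dione (racemic, enolisable) | COc1ccc(C(=O)C(OC)C(=O)c2c(OC)c(OC)c(OCc3ccccc3)c(OC)c2OC)cc1
A4 | alternative 2 | 3-tert-butoxy-4-methoxycyclobut-3-ene-1,2-dione | COC1=C(OC(C)(C)C)C(=O)C1=O
A5 | alternative 2 | 5-bromo-3-methoxy-2-(4-methoxyphenyl)-4H-pyran-4-one | COc1ccc(-c2occ(Br)c(=O)c2OC)cc1
A6 | alternative 2 | 2-tert-butoxy-4-hydroxy-3-methoxy-4-[5-methoxy-6-(4-methoxyphenyl)-4-oxo-4H-pyran-3-yl]cyclobut-2-en-1-one (racemic) | COc1ccc(-c2occ(C3(O)C(OC)=C(OC(C)(C)C)C3=O)c(=O)c2OC)cc1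
A7 | alternative 2 | 7-tert-butoxy-5,8-dihydroxy-3,6-dimethoxy-2-(4-methoxyphenyl)-4H-chromen-4-one | COc1ccc(-c2oc3c(O)c(OC(C)(C)C)c(OC)c(O)c3c(=O)c2OC)cc1
A8 | alternative 3 | kojic acid (5-hydroxy-2-(hydroxymethyl)-4H-pyran-4-one) | OCc1cc(=O)c(O)co1
A9 | alternative 3 | methyl 2,4-dimethoxy-4-[5-methoxy-6-(4-methoxyphenyl)-4-oxo-4H-pyran-2-yl]-3-oxobutanoate (mixture of stereoisomers, enolisable) | COc1ccc(-c2oc(C(OC)C(=O)C(OC)C(=O)OC)cc(=O)c2OC)cc1
A10 | alternative 3 | 5,7-dihydroxy-3,6,8-trimethoxy-2-(4-methoxyphenyl)-4H-chromen-4-one | COc1ccc(-c2oc3c(OC)c(O)c(OC)c(O)c3c(=O)c2OC)cc1
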